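**Plan**

- Each half is numbered as a tetralin: C1 carries the methyl, C4 the isopropyl, C4a/C8a are the fusion atoms, C7 carries oxygen and C8 the biaryl bond.
- Retrosynthetic cuts, in order: the two O–CH3 bonds, the two C4–H bonds (from C4–B), the two C4–isopropyl bonds, C4–O back to the ketone, the two C4–C4a bonds, the side-chain C–C bonds, and last C8–C8'.
- Forward: an Ullmann coupling makes the biaryl first, both side chains are grown from the formyl groups, both saturated rings close together onto C4a, and the isopropyl groups come last.
- Enabling feature: C4 is a benzylic methine on C4a, para to the C7 oxygen. This lets the C4 ketone form by acylation at C4a, and the derived benzylic C4–O carbamate can be lithiated and exchanged for C4–isopropyl.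
- Stereochemistry: C1 (S) comes from a copper-catalysed asymmetric allylic methylation, and C4–O (S, trans to the C1 methyl) from an oxazaborolidine reduction. C4–isopropyl (cis to the methyl) follows from retention then inversion in the lithiation–borylation and retention in the protodeboronation.

Key step: step 11

Assumption 1: the target is drawn without a descriptor for the C8–C8' axis, so the four carbon stereocentres (1S,4S in each half) are taken as the defined stereochemistry; the axis should be configurationally stable from 6 on, compounds 11–23 are carried as both axial forms (same SMILES), separable as diastereomers at 14 or at the end.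

Assumption 2: the facial sense of the CuBr·SMe2/Taniaphos system is taken from the parent cinnamyl bromide/MeMgBr reaction ((R,Rp) ligand giving the S centre); the ligand antipode would be used if a mono-aryl model shows the opposite sense.

**Route**

Step 1
Reactants: 1 3-methoxy-4-methylbenzaldehyde
Product: 5 2-iodo-3-methoxy-4-methylbenzaldehyde, via lithium amino alkoxide 2 (not isolated), via ortho-lithiated amino alkoxide 3 (not isolated), via iodinated amino alkoxide 4 (not isolated)
Conditions: Me2NCH2CH2N(Li)Me (from Me2NCH2CH2NHMe + n-BuLi), THF, −20 °C; n-BuLi (3 equiv), −20 °C; I2, −78 °C → rt; aq. HCl, Na2S2O3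
Reagents that add atoms: iodine, [I][I]
Why: In-situ masking of the aldehyde as a lithium α-amino alkoxide gives a directing group that, together with the methoxy group (whose other ortho position is blocked by methyl), steers directed ortho-metalation to the carbon between them, and iodine quench followed by hydrolysis returns the aldehyde.

Step 2
Reactants: 5 2-iodo-3-methoxy-4-methylbenzaldehyde (two molecules)
Product: 6 2,2'-dimethoxy-3,3'-dimethylbiphenyl-6,6'-dicarbaldehyde
Conditions: Cu powder (activated), DMF, 150 °C
Reagents that add atoms: none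
Why: Classical Ullmann homocoupling of an aryl iodide activated by an ortho formyl group, a standard entry to tetra-ortho-substituted biphenyl dialdehydes.

Step 3
Reactants: 6 biaryl dialdehyde; 7 vinylmagnesium bromide
Product: 8 6,6'-bis(1-hydroxyprop-2-enyl)-2,2'-dimethoxy-3,3'-dimethylbiphenyl (carbinol centres unassigned)
Conditions: CH2=CHMgBr (2.5 equiv), THF, −78 → 0 °C; aq. NH4Cl
Reagents that add atoms: vinylmagnesium bromide (7), C=C[Mg]Br
Why: Grignard 1,2-addition to both aldehydes; the carbinol configuration is irrelevant because the centres are erased in the next step.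

Step 4
Reactants: 8 bis(allylic alcohol)
Product: 9 6,6'-bis[(E)-3-bromoprop-1-enyl]-2,2'-dimethoxy-3,3'-dimethylbiphenyl
Conditions: PBr3, Et2O, 0 °C → rt
Reagents that add atoms: phosphorus tribromide, BrP(Br)Br
Why: Bromination of 1-arylallyl alcohols proceeds with allylic transposition (SN2' or ion-pair return) to the conjugated, thermodynamically preferred primary (E)-cinnamyl bromide.

Step 5
Reactants: 9 bis(cinnamyl bromide); 10 methylmagnesium bromide
Product: 11 6,6'-bis[(S)-but-3-en-2-yl]-2,2'-dimethoxy-3,3'-dimethylbiphenyl
Conditions: MeMgBr (2.6 equiv), CuBr·SMe2 (10 mol%), (R,Rp)-Taniaphos (C43H39FeNP2, 12 mol%), CH2Cl2, −78 °C, slow addition of 9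
Reagents that add atoms: methylmagnesium bromide (10), C[Mg]Br
Why: Copper-catalysed asymmetric allylic alkylation of cinnamyl bromides with MeMgBr is γ-selective (SN2') and gives the branched 3-arylbut-1-ene, the ferrocenyl diphosphine choosing the alkene face so that each new benzylic centre (the later C1) should be S.

Step 6
Reactants: 11 bis(butenyl)biaryl
Product: 12 (4S,4'S)-4,4'-(2,2'-dimethoxy-3,3'-dimethylbiphenyl-6,6'-diyl)dipentanal
Conditions: Rh(acac)(CO)2 (2 mol%), Xantphos (4 mol%), CO/H2 (1:1, 10 bar), toluene, 70 °C
Reagents that add atoms: carbon monoxide, [C-]#[O+]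
Why: Linear-selective rhodium-catalysed hydroformylation, in which the wide-bite-angle diphosphine and the α-branch direct the formyl group to the terminal carbon while CO pressure suppresses alkene migration, so the allylic benzylic centre should stay intact.

Step 7
Reactants: 12 bis-aldehyde
Product: 13 (4S,4'S)-4,4'-(2,2'-dimethoxy-3,3'-dimethylbiphenyl-6,6'-diyl)dipentanoic acid
Conditions: NaClO2, NaH2PO4, 2-methyl-2-butene, t-BuOH/H2O, 0 °C → rt
Reagents that add atoms: sodium chlorite, [Na+].[O-]Cl=O
Why: Pinnick oxidation converts aldehydes to acids under buffered conditions without touching the remote stereocentre, and the alkene scavenger keeps hypochlorous acid away from the electron-rich rings.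

Step 8
Reactants: 13 bis-acid
Product: 14 bis-tetralone, two (1S)-7-methoxy-1,6-dimethyl-4-oxotetralin units joined C8–C8' (local numbering)
Conditions: Eaton's reagent (P2O5 in MeSO3H), 25 → 45 °C
Reagents that add atoms: none
Why: Twofold intramolecular Friedel–Crafts acylation closes each six-membered ring at the only free position ortho to the side chain, which is para to the methoxy group and therefore strongly activated.

Step 9
Reactants: 14 bis-tetralone
Product: 15 trans bis-tetralol (1S,4S,1'S,4'S), each C4–OH trans to the C1 methyl
Conditions: (R)-2-methyl-CBS-oxazaborolidine [(R)-1-methyl-3,3-diphenyltetrahydro-1H,3H-pyrrolo[1,2-c][1,3,2]oxazaborole, 0.4 equiv], BH3·SMe2, THF, −20 °C; MeOH quench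
Reagents that add atoms: none
Why: Corey–Bakshi–Shibata reduction, in which the (R)-oxazaborolidine differentiates the aryl and methylene flanks of the ketone and delivers hydride to the face that gives the S carbinol, so the hydroxyl is set trans to the remote C1 methyl under catalyst control, as known for 4-substituted 1-tetralones.

Step 10
Reactants: 15 trans bis-tetralol; 16 N,N-diisopropylcarbamoyl chloride
Product: 17 trans bis(N,N-diisopropylcarbamate) (1S,4S,1'S,4'S)
Conditions: iPr2NCOCl (3 equiv), Et3N (4 equiv), CH2Cl2, reflux
Reagents that add atoms: N,N-diisopropylcarbamoyl chloride (16), CC(C)N(C(C)C)C(Cl)=O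
Why: O-Carbamoylation of secondary benzylic alcohols under basic conditions leaves both stereocentres untouched and installs the group needed for α-lithiation.

Step 11
Reactants: 17 trans bis-carbamate; 18 isopropylboronic acid pinacol ester
Product: 21 bis(tertiary boronic ester), via dilithiated bis-carbamate 19 (not isolated), via bis-boronate complex 20 (not isolated)
Conditions: s-BuLi (2.6 equiv), Et2O, −78 °C, 1 h; 18 (3 equiv), −78 °C, 1 h; MgBr2 in MeOH (1 M), −78 °C → rt, then 40 °C
Reagents that add atoms: isopropylboronic acid pinacol ester (18), CC(C)B1OC(C)(C)C(C)(C)O1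
Why: sec-Butyllithium, guided by the carbamate carbonyl, removes the benzylic C4–H of each half to give a lithiated carbamate that is configurationally stable at −78 °C, and the pinacol boronate traps it with retention to give boronate complex 20. On warming with MgBr2/MeOH the isopropyl group shifts from boron to C4 antiperiplanar to the departing carbamate (1,2-metalate rearrangement), inverting C4 and forming the C4–isopropyl bond of each half. The closest known reaction type is the lithiation–borylation of enantioenriched secondary benzylic carbamates, open-chain and tetralin-1-yl, with secondary alkyl pinacol boronates, a Matteson-type homologation. No ring is closed. Each new boron-bearing quaternary C4 is controlled only by the configuration of the carbamate carbon (retention, then inversion), so the S carbamate should give boron trans and isopropyl cis to the C1 methyl whatever the remote C1 centre or the axis. The step needs site-selective deprotonation and irreversible onward reaction of the hindered boronate: the carbamate makes C4–H by far the most acidic site (no free position ortho to methoxy, C1–H unactivated), MgBr2 accelerates the migration, and methanol destroys any lithiated carbamate released by reversal.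

Step 12
Reactants: 21 bis(tertiary boronic ester)
Product: 22 target bis(methyl ether) (1S,4S,1'S,4'S), isopropyl cis to methyl in each half
Conditions: TBAF·3H2O (6 equiv), toluene, 60 °C
Reagents that add atoms: none
Why: Fluoride-promoted protodeboronation of tertiary benzylic pinacol boronic esters by the hydrate water proceeds with retention, so hydrogen takes the place of boron trans to the C1 methyl.

Step 13
Reactants: 22 bis(methyl ether)
Product: 23 target biaryl bis-phenol (CNP0152871.1)
Conditions: BBr3 (5 equiv), CH2Cl2, −78 → 0 °C; H2O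
Reagents that add atoms: none
Why: BBr3 cleavage of aryl methyl ethers (borane–ether complexation, then bromide attack on methyl) frees both hindered phenols without affecting the benzylic C–H stereocentres.

**Compound list**

1 | 3-methoxy-4-methylbenzaldehyde | COc1cc(C=O)ccc1C | starting material
2 | lithium α-amino alkoxide of 1 with N,N,N'-trimethylethylenediamide | COc1cc(ccc1C)C(O[Li])N(C)CCN(C)C | intermediate
3 | C2-lithiated amino alkoxide | COc1c(C)ccc(C(O[Li])N(C)CCN(C)C)c1[Li] | intermediate
4 | C2-iodinated amino alkoxide | COc1c(C)ccc(C(O[Li])N(C)CCN(C)C)c1I | intermediate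
5 | 2-iodo-3-methoxy-4-methylbenzaldehyde | COc1c(C)ccc(C=O)c1I | intermediate
6 | 2,2'-dimethoxy-3,3'-dimethylbiphenyl-6,6'-dicarbaldehyde | COc1c(C)ccc(C=O)c1-c1c(OC)c(C)ccc1C=O | intermediate
7 | vinylmagnesium bromide | C=C[Mg]Br | starting material
8 | 6,6'-bis(1-hydroxyprop-2-enyl)-2,2'-dimethoxy-3,3'-dimethylbiphenyl | COc1c(C)ccc(C(O)C=C)c1-c1c(OC)c(C)ccc1C(O)C=C | intermediate
9 | 6,6'-bis[(E)-3-bromoprop-1-enyl]-2,2'-dimethoxy-3,3'-dimethylbiphenyl | COc1c(C)ccc(/C=C/CBr)c1-c1c(OC)c(C)ccc1/C=C/CBr | intermediate
10 | methylmagnesium bromide | C[Mg]Br | starting material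
11 | 6,6'-bis[(S)-but-3-en-2-yl]-2,2'-dimethoxy-3,3'-dimethylbiphenyl | COc1c(C)ccc([C@@H](C)C=C)c1-c1c(OC)c(C)ccc1[C@@H](C)C=C | intermediate
12 | (4S,4'S)-4,4'-(2,2'-dimethoxy-3,3'-dimethylbiphenyl-6,6'-diyl)dipentanal | COc1c(C)ccc([C@@H](C)CCC=O)c1-c1c(OC)c(C)ccc1[C@@H](C)CCC=O | intermediate
13 | (4S,4'S)-4,4'-(2,2'-dimethoxy-3,3'-dimethylbiphenyl-6,6'-diyl)dipentanoic acid | COc1c(C)ccc([C@@H](C)CCC(=O)O)c1-c1c(OC)c(C)ccc1[C@@H](C)CCC(=O)O | intermediate
14 | bis-tetralone, C8–C8' dimer of (1S)-7-methoxy-1,6-dimethyl-4-oxotetralin | COc1c(C)cc2c(c1-c1c(OC)c(C)cc3c1[C@@H](C)CCC3=O)[C@@H](C)CCC2=O | intermediate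
15 | trans bis-tetralol (1S,4S,1'S,4'S) | COc1c(C)cc2c(c1-c1c(OC)c(C)cc3c1[C@@H](C)CC[C@@H]3O)[C@@H](C)CC[C@@H]2O | intermediate
16 | N,N-diisopropylcarbamoyl chloride | CC(C)N(C(C)C)C(Cl)=O | starting material
17 | trans bis(N,N-diisopropylcarbamate) (1S,4S,1'S,4'S) | COc1c(C)cc2c(c1-c1c(OC)c(C)cc3c1[C@@H](C)CC[C@@H]3OC(=O)N(C(C)C)C(C)C)[C@@H](C)CC[C@@H]2OC(=O)N(C(C)C)C(C)C | intermediate
18 | isopropylboronic acid pinacol ester | CC(C)B1OC(C)(C)C(C)(C)O1 | starting material
19 | C4,C4'-dilithiated bis-carbamate (lithium in place of each C4–H) | COc1c(C)cc2c(c1-c1c(OC)c(C)cc3c1[C@@H](C)CC[C@]3([Li])OC(=O)N(C(C)C)C(C)C)[C@@H](C)CC[C@]2([Li])OC(=O)N(C(C)C)C(C)C | intermediate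
20 | dilithium bis(isopropyl pinacol boronate) complex | [Li+].[Li+].COc1c(C)cc2c(c1-c1c(OC)c(C)cc3c1[C@@H](C)CC[C@]3([B-]4(OC(C)(C)C(C)(C)O4)C(C)C)OC(=O)N(C(C)C)C(C)C)[C@@H](C)CC[C@]2([B-]4(OC(C)(C)C(C)(C)O4)C(C)C)OC(=O)N(C(C)C)C(C)C | intermediate
21 | bis(tertiary boronic ester) (1S,4S,1'S,4'S), Bpin trans and isopropyl cis to the C1 methyl | COc1c(C)cc2c(c1-c1c(OC)c(C)cc3c1[C@@H](C)CC[C@@]3(B4OC(C)(C)C(C)(C)O4)C(C)C)[C@@H](C)CC[C@@]2(B4OC(C)(C)C(C)(C)O4)C(C)C | intermediate
22 | target bis(methyl ether) (1S,4S,1'S,4'S) | COc1c(C)cc2c(c1-c1c(OC)c(C)cc3c1[C@@H](C)CC[C@H]3C(C)C)[C@@H](C)CC[C@H]2C(C)C | intermediate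
23 | CNP0152871.1, C8–C8' dimer of (1S,4S)-4-isopropyl-1,6-dimethyltetralin-7-ol | Cc1cc2c(c(-c3c(O)c(C)cc4c3[C@@H](C)CC[C@H]4C(C)C)c1O)[C@@H](C)CC[C@H]2C(C)C | target

**Totals**

Total step count: 13. Longest linear sequence: 13 steps (1 → 23).

**Steps most likely to fail**

Step 11 (key step). The twofold deprotonation may stay incomplete, the hindered boronate may revert to the lithiated carbamate before migration (eroding stereochemical fidelity), or the isopropyl shift may be too slow. The fallback sets out from bis-tetralone 14 and returns at 22. Isopropylmagnesium chloride with anhydrous CeCl3 (THF, −78 °C) would add to both ketones to give the bis(tertiary benzylic alcohol) F1, whose carbinol configuration is immaterial. Acid dehydration (p-TsOH, toluene, 60 °C) would give the bis(4-isopropyl-1,2-dihydronaphthalene) F2. Hydrogenation over Pd/C (H2, EtOAc) should add hydrogen to the face opposite the C1 methyl, which the peri biaryl holds pseudoaxial, to give the cis compound 22. The C4 centre then rests on substrate control instead of stereospecific transfer.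

Step 5. The ortho biaryl substituent may lower the branched-to-linear selectivity and the facial selectivity of the allylic methylation, and any error is incurred twice. The fallback sets out from dialdehyde 6 and returns at bis-acid 13, bypassing steps 3–7. Addition of methylmagnesium bromide 10 would give the bis(1-hydroxyethyl)biaryl F3, and Dess–Martin oxidation the bis(methyl ketone) F4. A Wittig reaction with the ylide from (2-carboxyethyl)triphenylphosphonium bromide (NaHMDS, THF) would give the bis[(E)-4-arylpent-3-enoic acid] F5. Carboxyl-directed asymmetric hydrogenation with a chiral spiro phosphine–oxazoline iridium complex, [Ir(cod)(L)]BArF (H2, Et3N, MeOH), using the ligand enantiomer that gives the S acid, would then set C1 by hydrogenation instead of allylic substitution.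

Step 12. Protodeboronation of a hindered, electron-rich tertiary benzylic boronic ester may be slow, and forcing it may open a non-retentive pathway or elimination. The fallback sets out from 21 and returns at 22. Oxidation (NaOH, H2O2, THF, 0 °C) with retention would give the bis(tertiary alcohol) F6. Ionic hydrogenation (Et3SiH, CF3CO2H, CH2Cl2, −40 °C) would pass through the C4 cation stabilised by the para methoxy group, with hydride expected to arrive anti to the pseudoaxial C1 methyl, giving the cis compound 22.

**Further compounds**

F1 | step 11 | bis(tertiary alcohol) from isopropyl Grignard addition to 14 (C4 configuration unassigned) | COc1c(C)cc2c(c1-c1c(OC)c(C)cc3c1[C@@H](C)CCC3(O)C(C)C)[C@@H](C)CCC2(O)C(C)C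
F2 | step 11 | bis[(1S)-4-isopropyl-7-methoxy-1,6-dimethyl-1,2-dihydronaphthalen-8-yl] | COc1c(C)cc2c(c1-c1c(OC)c(C)cc3c1[C@@H](C)CC=C3C(C)C)[C@@H](C)CC=C2C(C)C
F3 | step 5 | 6,6'-bis(1-hydroxyethyl)-2,2'-dimethoxy-3,3'-dimethylbiphenyl | COc1c(C)ccc(C(C)O)c1-c1c(OC)c(C)ccc1C(C)O
F4 | step 5 | 6,6'-diacetyl-2,2'-dimethoxy-3,3'-dimethylbiphenyl | COc1c(C)ccc(C(C)=O)c1-c1c(OC)c(C)ccc1C(C)=O
F5 | step 5 | (3E,3'E)-4,4'-(2,2'-dimethoxy-3,3'-dimethylbiphenyl-6,6'-diyl)bis(pent-3-enoic acid) | COc1c(C)ccc(/C(C)=C/CC(=O)O)c1-c1c(OC)c(C)ccc1/C(C)=C/CC(=O)O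
F6 | step 12 | bis(tertiary alcohol) from oxidation of 21, C4–OH trans to the C1 methyl | COc1c(C)cc2c(c1-c1c(OC)c(C)cc3c1[C@@H](C)CC[C@@]3(O)C(C)C)[C@@H](C)CC[C@@]2(O)C(C)C
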